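Slowness was what I watched in this flask: by its forward rate at the charged levels, the starting complex had a half-life of 12 h in the first exchange, shorter than the 25 h run.

starting complex 10 mM; incoming ligand 30.0 mM; time 25 h

    starting complex + incoming ligand ⇌ leaving ligand + complex with one exchanged (K1 = 0.42, k1 = 5.3 × 10⁻⁴ M⁻¹ s⁻¹)
    complex with one exchanged + incoming ligand ⇌ leaving ligand + complex with two exchanged (K2 = 3.1, k2 = 3.0 × 10⁻⁵ M⁻¹ s⁻¹)
    leaving ligand + incoming ligand ⇌ idle adduct, settled at all times (K3 = 20 M⁻¹)
    leaving ligand → by-product carried off (k4 = 2.0 × 10⁻⁴ s⁻¹)
    crystals ⇌ complex with one exchanged, rate k5*(cs5 - [complex with one exchanged]) while solid is left; crystals form when [complex with one exchanged] > cs5 (cs5 = 4.7 mM, k5 = 0.0028 s⁻¹)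

- for complex with one exchanged the crystals are counted in
- for leaving ligand the idle adduct is counted in
- as a solid, counted per litre of solution: crystals
- run time (flask): 25 h

1. part of the starting complex that has reacted at 25 h
2. share of the unused incoming ligand that is free and not bound as idle adduct, at 25 h

**Ligand dose.** The rate constant of the first exchange times the charged incoming ligand times the time came to 1.43; I called this product the ligand dose. I left out the way back, and also the second exchange, whose forward half-life of 8.9 d was far longer than the run.

**My bracket.** With the ligand held at its charge, pseudo-first-order, the fraction reacted was one minus the exponential of minus the dose, 76.1%, my first ceiling. Each whole unit of fraction reacted cost the ligand 0.333 of its charge, so holding the ligand through the run at its level for my ceiling conversion gave a floor of 65.6%. The ligand curve sags, so its mean lay under the midpoint of its fall; putting the floor back at half weight lowered the ceiling to 72.0%. Another round gave a floor of 66.3% and a ceiling of 72.0%.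

**The forecast.** The forecast gave 69% reacted and 99.6% of the unused ligand free, on the ground that “the leaving ligand is removed quickly”. Its conversion was higher than my floor and lower than my ceiling.

**The run.** The flask gave 69.3% reacted and 99.6% free, higher than my floor and lower than my ceiling. At 25.0 h the first exchange still used incoming ligand 12 times as fast as the second, by forward rates, and the flask held 66.8% complex with one exchanged, crystals counted, against 2.45% complex with two exchanged. A shift of 5 points in conversion took incoming ligand at 26.3 mM or 34.3 mM. The neighbour flask with 12 mM of incoming ligand had a dose of 0.572; one round bracketed it between 30.5% and 39.3%, and that flask gave 37.0%.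

The rate constants were chosen freely; the run is a simulation.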